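The cyclohexene ring of the bicyclic core (C3a, C4, C5, C6, C7, C7a; 1H-indene locants, C4 carrying the carboxyl) is a Diels–Alder retron whose diene is itself cut at its central C6–C7 bond; the cyclopentene carbons C1–C3 act as a three-atom tether. In one operation a Stille coupling joins a C7 alkenylstannane, which carries the dienophile and the C1 methyl stereocentre, to a C6 bromotriene, and the tetraene so formed cyclises by intramolecular Diels–Alder reaction. This makes C6–C7 (the ring alkene), the C4–C5 bond between the two quaternary carbons and the trans ring-fusion bond C3a–C7a, and sets four stereocentres from C1. Ester cleavage ends the route.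

Key step: step 14

Remark: the thermal cycloaddition is assumed to run through the ester-endo, tether-exo transition state, which leads to the relative configuration of the target.

Step 1
Reactants: 1 methyl (R)-3-hydroxy-2-methylpropanoate
Product: 2 methyl (R)-3-[(tert-butyldimethylsilyl)oxy]-2-methylpropanoate
Conditions: TBSCl, imidazole, CH2Cl2, 0 to 23 °C
Reagents that add atoms: TBSCl, CC(C)(C)[Si](C)(C)Cl
Why: Imidazole-mediated silylation of the primary alcohol; the stereocentre is not involved.

Step 2
Reactants: 2 methyl (R)-3-[(tert-butyldimethylsilyl)oxy]-2-methylpropanoate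
Product: 3 (R)-3-[(tert-butyldimethylsilyl)oxy]-2-methylpropanal
Conditions: i-Bu2AlH (1.1 equiv), CH2Cl2, −78 °C; aq. potassium sodium tartrate
Reagents that add atoms: none
Why: Partial ester reduction, since the aluminium hemiacetal is stable at −78 °C and gives the aldehyde only on work-up; the aldehyde is used cold and crude to keep the α-stereocentre intact.

Step 3
Reactants: 3 (R)-3-[(tert-butyldimethylsilyl)oxy]-2-methylpropanal
Product: 4 (S)-tert-butyl[(4,4-dibromo-2-methylbut-3-en-1-yl)oxy]dimethylsilane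
Conditions: CBr4, PPh3, Zn dust, CH2Cl2, 23 °C (ylide pre-formed); then 3, 0 °C
Reagents that add atoms: carbon tetrabromide, BrC(Br)(Br)Br
Why: First stage of the Corey–Fuchs sequence (Wittig-type dibromoolefination); the zinc-generated ylide reacts under neutral conditions, so neither the silyl ether nor the α-stereocentre should suffer.

Step 4
Reactants: 4 (S)-tert-butyl[(4,4-dibromo-2-methylbut-3-en-1-yl)oxy]dimethylsilane
Product: 6 (S)-tert-butyldimethyl[(2-methylpent-3-yn-1-yl)oxy]silane, via lithium acetylide 5 (not isolated)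
Conditions: n-BuLi (2.2 equiv), THF, −78 to 0 °C; then MeI, −78 to 23 °C
Reagents that add atoms: iodomethane, CI
Why: Second stage of the Corey–Fuchs alkyne synthesis: Br/Li exchange and elimination give the lithium acetylide, which is C-methylated by iodomethane.

Step 5
Reactants: 6 (S)-tert-butyldimethyl[(2-methylpent-3-yn-1-yl)oxy]silane
Product: 7 (S,E)-tert-butyldimethyl{[2-methyl-4-(tributylstannyl)pent-3-en-1-yl]oxy}silane
Conditions: Bu3SnH, PdCl2(PPh3)2 (3 mol %), THF, 0 to 23 °C
Reagents that add atoms: tributyltin hydride, CCCC[SnH](CCCC)CCCC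
Why: Palladium-catalysed syn-hydrostannation; tin should go to the less hindered, methyl-bearing alkyne carbon remote from the branched stereocentre, and syn addition fixes the E geometry (H and Sn cis).

Step 6
Reactants: 7 (S,E)-tert-butyldimethyl{[2-methyl-4-(tributylstannyl)pent-3-en-1-yl]oxy}silane
Product: 8 (S,E)-2-methyl-4-(tributylstannyl)pent-3-en-1-ol
Conditions: Bu4NF, THF, 0 °C
Reagents that add atoms: none
Why: Fluoride cleavage of the Si–O bond; the alkenyl–tin bond is inert to fluoride under these conditions.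

Step 7
Reactants: 8 (S,E)-2-methyl-4-(tributylstannyl)pent-3-en-1-ol
Product: 9 (S,E)-2-methyl-4-(tributylstannyl)pent-3-enal
Conditions: Dess–Martin periodinane, pyridine, CH2Cl2, 0 °C; crude product used at once
Reagents that add atoms: none
Why: Dess–Martin oxidation under buffered, non-basic conditions; the α-stereogenic β,γ-unsaturated aldehyde is not stored, to avoid epimerisation or conjugation.

Step 8
Reactants: 10 methyl 2-[bis(2,2,2-trifluoroethoxy)phosphoryl]acetate
Product: 11 methyl 2-[bis(2,2,2-trifluoroethoxy)phosphoryl]butanoate (racemic)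
Conditions: KOt-Bu (1.0 equiv), EtI, THF, 0 to 23 °C
Reagents that add atoms: iodoethane, CCI
Why: SN2 C-alkylation of the stabilised phosphonoacetate anion; one equivalent of base limits dialkylation.

Step 9
Reactants: 9 (S,E)-2-methyl-4-(tributylstannyl)pent-3-enal; 11 methyl 2-[bis(2,2,2-trifluoroethoxy)phosphoryl]butanoate
Product: 12 methyl (2Z,4R,5E)-2-ethyl-4-methyl-6-(tributylstannyl)hepta-2,5-dienoate
Conditions: 11, KN(SiMe3)2, 18-crown-6, THF, −78 °C; then 9, −78 °C
Reagents that add atoms: none
Why: Still–Gennari olefination: the electron-poor phosphonate with a dissociated potassium counter-ion eliminates fast from the kinetic adduct and gives the Z trisubstituted enoate (ester cis to the chain); the weakly basic anion at −78 °C should leave the stereocentre untouched.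

Step 10
Reactants: 12 methyl (2Z,4R,5E)-2-ethyl-4-methyl-6-(tributylstannyl)hepta-2,5-dienoate
Product: 13 (2Z,4R,5E)-2-ethyl-4-methyl-6-(tributylstannyl)hepta-2,5-dien-1-ol
Conditions: i-Bu2AlH (2.5 equiv), CH2Cl2, −78 °C; aq. potassium sodium tartrate
Reagents that add atoms: none
Why: 1,2-Reduction of the enoate to the allylic alcohol by an aluminium hydride; alkene geometry and the C–Sn bond are not affected.

Step 11
Reactants: 13 (2Z,4R,5E)-2-ethyl-4-methyl-6-(tributylstannyl)hepta-2,5-dien-1-ol; 14 methyl 2-(triphenyl-λ5-phosphanylidene)propanoate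
Product: 16 methyl (2E,4Z,6R,7E)-4-ethyl-2,6-dimethyl-8-(tributylstannyl)nona-2,4,7-trienoate, via Z-enal 15 (not isolated)
Conditions: activated MnO2 (15 equiv), 14 (2 equiv), CH2Cl2, 40 °C
Reagents that add atoms: none
Why: Tandem allylic oxidation–Wittig reaction: the Z-enal is trapped by the stabilised ylide as it forms, before it can isomerise, and the stabilised ylide gives the E-configured new alkene.

Step 12
Reactants: 17 2-ethylacrolein (2-methylidenebutanal)
Product: 19 (E)-2-(bromomethylidene)butanal, via dibromo aldehyde 18 (not isolated)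
Conditions: Br2 (1.0 equiv), CH2Cl2, −78 to 0 °C; then Et3N, 0 to 23 °C
Reagents that add atoms: bromine, BrBr
Why: Bromine addition to the alkene followed by amine-induced E2 loss of HBr through the more acidic CH2Br hydrogens (bromination–dehydrobromination); the E isomer with Br anti to the formyl group is the thermodynamically preferred one.

Step 13
Reactants: 19 (E)-2-(bromomethylidene)butanal; 20 diethyl [(E)-3-phenylprop-2-en-1-yl]phosphonate
Product: 21 [(1E,3E,5E)-6-bromo-5-ethylhexa-1,3,5-trien-1-yl]benzene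
Conditions: 20, NaN(SiMe3)2, THF, −78 °C; then 19, −78 to 0 °C
Reagents that add atoms: none
Why: Horner–Wadsworth–Emmons olefination with the allylic phosphonate anion; 1,2-addition at low temperature and syn-elimination give the E alkene, and the bromoalkene geometry is carried through unchanged.

Step 14
Reactants: 16 methyl (2E,4Z,6R,7E)-4-ethyl-2,6-dimethyl-8-(tributylstannyl)nona-2,4,7-trienoate; 21 [(1E,3E,5E)-6-bromo-5-ethylhexa-1,3,5-trien-1-yl]benzene
Product: 23 methyl (1R,3aR,4R,5S,7aS)-3,5-diethyl-1,4,7-trimethyl-5-[(1E,3E)-4-phenylbuta-1,3-dien-1-yl]-3a,4,5,7a-tetrahydro-1H-indene-4-carboxylate, via tetraene ester 22 (not isolated)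
Conditions: Pd(PPh3)4 (10 mol %), CuI (20 mol %), CsF (2 equiv), degassed DMF, 45 °C; then 90 °C in the same flask
Reagents that add atoms: none
Why: Zerovalent palladium inserts into the C–Br bond of 21, CuI/CsF-assisted transmetalation from tin and reductive elimination join C6 to C7 with retention of both alkene geometries (Stille coupling), and the resulting tetraene 22 undergoes on warming a thermal type 1 intramolecular Diels–Alder reaction of its 7,9-diene with its 2,3-enoate (chain locants of 22); the closest known reaction type is the domino Stille/intramolecular Diels–Alder sequence. The cyclohexene closes by suprafacial [4+2] cycloaddition (C4–C5 and C3a–C7a bonds, C6=C7 alkene), and the same C3a–C7a bond closes the cyclopentene across the three-atom Z-alkene tether. C5 follows from the E geometry of the ethyl-bearing diene terminus, C4 and C3a from the E dienophile reacting with the ester endo and the tether exo, which also makes the ring fusion trans, and C7a from the E geometry of the other diene terminus. The absolute sense comes from C1: allylic 1,3-strain with the C7 methyl puts the C1 hydrogen in the diene plane and the C1 methyl anti to the incoming dienophile. The step needs endo over exo selectivity and attack on one diene face; the rigid Z-alkene tether and the 1,3-strain are expected to secure both, and the E geometry of the 7,8-alkene rules out the competing cycloaddition of the dienoate onto the 9,10-alkene.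

Step 15
Reactants: 23 methyl (1R,3aR,4R,5S,7aS)-3,5-diethyl-1,4,7-trimethyl-5-[(1E,3E)-4-phenylbuta-1,3-dien-1-yl]-3a,4,5,7a-tetrahydro-1H-indene-4-carboxylate
Product: 24 (1R,3aR,4R,5S,7aS)-3,5-diethyl-1,4,7-trimethyl-5-[(1E,3E)-4-phenylbuta-1,3-dien-1-yl]-3a,4,5,7a-tetrahydro-1H-indene-4-carboxylic acid
Conditions: n-PrSLi (5 equiv), HMPA, 23 °C; then 1 M HCl
Reagents that add atoms: none
Why: Nucleophilic ester cleavage by SN2 attack of thiolate at the O-methyl group, which avoids the carbonyl carbon shielded by two adjacent quaternary centres; no stereocentre is touched.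

Compound list
1 | methyl (R)-3-hydroxy-2-methylpropanoate | OC[C@@H](C)C(=O)OC | starting material
2 | methyl (R)-3-[(tert-butyldimethylsilyl)oxy]-2-methylpropanoate | CC(C)(C)[Si](C)(C)OC[C@@H](C)C(=O)OC | intermediate
3 | (R)-3-[(tert-butyldimethylsilyl)oxy]-2-methylpropanal | CC(C)(C)[Si](C)(C)OC[C@@H](C)C=O | intermediate
4 | (S)-tert-butyl[(4,4-dibromo-2-methylbut-3-en-1-yl)oxy]dimethylsilane | CC(C)(C)[Si](C)(C)OC[C@@H](C)C=C(Br)Br | intermediate
5 | lithium (S)-4-[(tert-butyldimethylsilyl)oxy]-3-methylbut-1-yn-1-ide (lithium acetylide) | CC(C)(C)[Si](C)(C)OC[C@@H](C)C#C[Li] | intermediate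
6 | (S)-tert-butyldimethyl[(2-methylpent-3-yn-1-yl)oxy]silane | CC(C)(C)[Si](C)(C)OC[C@@H](C)C#CC | intermediate
7 | (S,E)-tert-butyldimethyl{[2-methyl-4-(tributylstannyl)pent-3-en-1-yl]oxy}silane | CC(C)(C)[Si](C)(C)OC[C@@H](C)/C=C(\C)[Sn](CCCC)(CCCC)CCCC | intermediate
8 | (S,E)-2-methyl-4-(tributylstannyl)pent-3-en-1-ol | OC[C@@H](C)/C=C(\C)[Sn](CCCC)(CCCC)CCCC | intermediate
9 | (S,E)-2-methyl-4-(tributylstannyl)pent-3-enal | O=C[C@@H](C)/C=C(\C)[Sn](CCCC)(CCCC)CCCC | intermediate
10 | methyl 2-[bis(2,2,2-trifluoroethoxy)phosphoryl]acetate | COC(=O)CP(=O)(OCC(F)(F)F)OCC(F)(F)F | starting material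
11 | methyl 2-[bis(2,2,2-trifluoroethoxy)phosphoryl]butanoate (racemic) | CCC(C(=O)OC)P(=O)(OCC(F)(F)F)OCC(F)(F)F | intermediate
12 | methyl (2Z,4R,5E)-2-ethyl-4-methyl-6-(tributylstannyl)hepta-2,5-dienoate | CC/C(C(=O)OC)=C/[C@@H](C)/C=C(\C)[Sn](CCCC)(CCCC)CCCC | intermediate
13 | (2Z,4R,5E)-2-ethyl-4-methyl-6-(tributylstannyl)hepta-2,5-dien-1-ol | CC/C(CO)=C/[C@@H](C)/C=C(\C)[Sn](CCCC)(CCCC)CCCC | intermediate
14 | methyl 2-(triphenyl-λ5-phosphanylidene)propanoate | COC(=O)C(C)=P(c1ccccc1)(c1ccccc1)c1ccccc1 | starting material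
15 | (2Z,4R,5E)-2-ethyl-4-methyl-6-(tributylstannyl)hepta-2,5-dienal (Z-enal) | CC/C(C=O)=C/[C@@H](C)/C=C(\C)[Sn](CCCC)(CCCC)CCCC | intermediate
16 | methyl (2E,4Z,6R,7E)-4-ethyl-2,6-dimethyl-8-(tributylstannyl)nona-2,4,7-trienoate | COC(=O)/C(C)=C/C(CC)=C\[C@@H](C)/C=C(\C)[Sn](CCCC)(CCCC)CCCC | intermediate
17 | 2-ethylacrolein (2-methylidenebutanal) | CCC(=C)C=O | starting material
18 | 2-bromo-2-(bromomethyl)butanal (racemic; dibromo aldehyde) | CCC(Br)(CBr)C=O | intermediate
19 | (E)-2-(bromomethylidene)butanal | CC/C(C=O)=C\Br | intermediate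
20 | diethyl [(E)-3-phenylprop-2-en-1-yl]phosphonate | CCOP(=O)(OCC)C/C=C/c1ccccc1 | starting material
21 | [(1E,3E,5E)-6-bromo-5-ethylhexa-1,3,5-trien-1-yl]benzene | CC/C(=C\Br)/C=C/C=C/c1ccccc1 | intermediate
22 | methyl (2E,4Z,6S,7E,9E,11E,13E)-4,10-diethyl-2,6,8-trimethyl-14-phenyltetradeca-2,4,7,9,11,13-hexaenoate (tetraene ester) | COC(=O)/C(C)=C/C(CC)=C\[C@@H](C)/C=C(C)/C=C(CC)/C=C/C=C/c1ccccc1 | intermediate
23 | methyl (1R,3aR,4R,5S,7aS)-3,5-diethyl-1,4,7-trimethyl-5-[(1E,3E)-4-phenylbuta-1,3-dien-1-yl]-3a,4,5,7a-tetrahydro-1H-indene-4-carboxylate | CCC1=C[C@@H](C)[C@@H]2C(C)=C[C@@](/C=C/C=C/c3ccccc3)(CC)[C@](C)(C(=O)OC)[C@@H]12 | intermediate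
24 | (1R,3aR,4R,5S,7aS)-3,5-diethyl-1,4,7-trimethyl-5-[(1E,3E)-4-phenylbuta-1,3-dien-1-yl]-3a,4,5,7a-tetrahydro-1H-indene-4-carboxylic acid | CCC1=C[C@@H](C)[C@@H]2C(C)=C[C@@](/C=C/C=C/c3ccccc3)(CC)[C@](C)(C(=O)O)[C@@H]12 | target

Total step count: 15. Longest linear sequence: 12 steps (steps 1–7, 9–11, 14 and 15, from compound 1).

Steps most likely to fail

Step 14. Transmetalation of the α-methyl alkenylstannane may be slow, so that protodestannylation and homocoupling compete; during the heating phase some material may leak through the exo (cis-fused) transition state or suffer E/Z isomerisation. The fallback reverses the polarity of the coupling and uses boron, while still forming both bonds in one flask. It sets out from 16 and 21. Iododestannylation of 16 (I2, CH2Cl2, 0 °C) should give, with retention, methyl (2E,4Z,6R,7E)-4-ethyl-8-iodo-2,6-dimethylnona-2,4,7-trienoate F1. Miyaura borylation of 21 (B2pin2, PdCl2(PPh3)2, PPh3, KOPh, toluene, 50 °C) should give 2-[(1E,3E,5E)-2-ethyl-6-phenylhexa-1,3,5-trien-1-yl]-4,4,5,5-tetramethyl-1,3,2-dioxaborolane F2. Suzuki–Miyaura coupling of F1 with F2 (Pd(PPh3)4, aq. K3PO4, THF, 23 °C) would form the same tetraene 22, which is warmed in the same flask and comes back to the route at 23.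

Step 5. Regiocontrol in the addition of the palladium hydride/stannyl pair across the unsymmetrical internal alkyne may be poor, placing tin next to the stereocentre, and tin hydride may be lost to hexabutylditin. The fallback sets out from 6. Hydrozirconation with excess Cp2Zr(H)Cl (THF, 50 °C, so that zirconium settles on the methyl-bearing carbon) and an iodine quench should give (S,E)-tert-butyl[(4-iodo-2-methylpent-3-en-1-yl)oxy]dimethylsilane F3. Iodine–lithium exchange (t-BuLi, Et2O, −78 °C) and trapping with Bu3SnCl comes back to the route at 7.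

Step 15. The SN2 demethylation of the very hindered ester may stall, or the thiolate may attack the polyene on prolonged exposure. The fallback replaces dealkylation by a redox detour and sets out from 23. Reduction with LiAlH4 (THF, 0 °C to reflux) should give [(1R,3aR,4R,5S,7aS)-3,5-diethyl-1,4,7-trimethyl-5-[(1E,3E)-4-phenylbuta-1,3-dien-1-yl]-3a,4,5,7a-tetrahydro-1H-inden-4-yl]methanol F4. Dess–Martin oxidation should give the corresponding 1H-indene-4-carbaldehyde F5, and Pinnick oxidation (NaClO2, NaH2PO4, 2-methyl-2-butene, t-BuOH/H2O) comes back to the route at 24.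

Further compounds
F1 | step 14 | methyl (2E,4Z,6R,7E)-4-ethyl-8-iodo-2,6-dimethylnona-2,4,7-trienoate | COC(=O)/C(C)=C/C(CC)=C\[C@@H](C)/C=C(\C)I
F2 | step 14 | 2-[(1E,3E,5E)-2-ethyl-6-phenylhexa-1,3,5-trien-1-yl]-4,4,5,5-tetramethyl-1,3,2-dioxaborolane | CC/C(=C\B1OC(C)(C)C(C)(C)O1)/C=C/C=C/c1ccccc1
F3 | step 5 | (S,E)-tert-butyl[(4-iodo-2-methylpent-3-en-1-yl)oxy]dimethylsilane | CC(C)(C)[Si](C)(C)OC[C@@H](C)/C=C(\C)I
F4 | step 15 | [(1R,3aR,4R,5S,7aS)-3,5-diethyl-1,4,7-trimethyl-5-[(1E,3E)-4-phenylbuta-1,3-dien-1-yl]-3a,4,5,7a-tetrahydro-1H-inden-4-yl]methanol | CCC1=C[C@@H](C)[C@@H]2C(C)=C[C@@](/C=C/C=C/c3ccccc3)(CC)[C@](C)(CO)[C@@H]12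
F5 | step 15 | (1R,3aR,4R,5S,7aS)-3,5-diethyl-1,4,7-trimethyl-5-[(1E,3E)-4-phenylbuta-1,3-dien-1-yl]-3a,4,5,7a-tetrahydro-1H-indene-4-carbaldehyde | CCC1=C[C@@H](C)[C@@H]2C(C)=C[C@@](/C=C/C=C/c3ccccc3)(CC)[C@](C)(C=O)[C@@H]12
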